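## Retrosynthetic overview

- The free acid is unmasked last from a 2-(trimethylsilyl)ethyl ester with fluoride, so the hindered benzoate and the epoxide never see hydrolysis or acid.
- The eleven-membered carbocycle is closed by an intramolecular Horner–Wadsworth–Emmons olefination that makes the (E)-enoate (ester trans to the benzoate carbon).
- The benzoate stereocentre is put directly onto the open-chain aldehyde by enamine-catalysed α-benzoyloxylation.
- The oxirane is made before the macrocycle, by Shi epoxidation of an open-chain (E)-trisubstituted alkene.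
- That alkene comes from a B-alkyl Suzuki union of 3,3-dimethylhex-5-en-1-ol with an (E)-vinyl iodide that already carries the phosphonoacetate. Ring order: oxirane first, eleven-membered ring second.

Assumption: the phosphonate-bearing carbon made in step 7 becomes an alkene carbon in step 12, so it is carried as both epimers and written without a stereo descriptor; the catalysts named are taken as purchasable.

## Route

Step 1
Reactants: 1 diethyl 2-(propan-2-ylidene)propanedioate; 2 allylmagnesium bromide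
Product: 3 diethyl 2-(2-methylpent-4-en-2-yl)propanedioate
Conditions: 2 (1.3 equiv, Et2O), CuI (5 mol%), THF, −30 → 0 °C; then 1 M HCl
Reagents that add atoms: none
Why: Copper-catalysed conjugate addition of the Grignard reagent to the doubly activated alkylidene malonate builds the gem-dimethyl quaternary carbon; no stereocentre is formed.

Step 2
Reactants: 3 diethyl 2-(2-methylpent-4-en-2-yl)propanedioate
Product: 4 ethyl 3,3-dimethylhex-5-enoate
Conditions: LiCl, H2O (2 equiv), DMSO, 160 °C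
Reagents that add atoms: none
Why: Krapcho dealkoxycarbonylation removes one ester group of the malonate and leaves the terminal alkene untouched.

Step 3
Reactants: 4 ethyl 3,3-dimethylhex-5-enoate
Product: 5 3,3-dimethylhex-5-en-1-ol
Conditions: LiAlH4, Et2O, 0 °C → rt; H2O / aq. NaOH work-up
Reagents that add atoms: none
Why: Hydride reduction of the ester gives the primary alcohol that later becomes the aldehyde carbon.

Step 4
Reactants: 6 pent-3-yn-1-ol
Product: 7 pent-3-yn-1-yl 4-methylbenzenesulfonate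
Conditions: TsCl, Et3N, DMAP (cat.), CH2Cl2, 0 °C → rt
Reagents that add atoms: 4-methylbenzenesulfonyl chloride, Cc1ccc(cc1)S(=O)(=O)Cl
Why: Sulfonylation turns the hydroxyl into a leaving group and removes the alkoxide that could misdirect the hydrometalation.

Step 5
Reactants: 7 pent-3-yn-1-yl 4-methylbenzenesulfonate
Product: 9 (3E)-4-iodopent-3-en-1-yl 4-methylbenzenesulfonate, via alkenylzirconocene chloride 8 (not isolated)
Conditions: Cp2Zr(H)Cl (2.2 equiv), THF, 50 °C; then I2, 0 °C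
Reagents that add atoms: iodine, II
Why: Hydrozirconation–iodination: syn addition of Zr–H, equilibration with excess reagent puts zirconium on the less hindered methyl-bearing carbon, and iodinolysis with retention gives the (E)-iodide (a minor regioisomer is removed by chromatography).

Step 6
Reactants: 10 2-(diethoxyphosphoryl)acetic acid; 11 2-(trimethylsilyl)ethanol
Product: 12 2-(trimethylsilyl)ethyl 2-(diethoxyphosphoryl)acetate
Conditions: DCC, DMAP (10 mol%), CH2Cl2, 0 °C → rt
Reagents that add atoms: none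
Why: Steglich esterification installs an ester that fluoride can cleave at the end without touching the benzoate or the epoxide.

Step 7
Reactants: 12 2-(trimethylsilyl)ethyl 2-(diethoxyphosphoryl)acetate; 9 (3E)-4-iodopent-3-en-1-yl 4-methylbenzenesulfonate
Product: 13 2-(trimethylsilyl)ethyl (5E)-2-(diethoxyphosphoryl)-6-iodohept-5-enoate
Conditions: 12 (1.5 equiv), NaH, DMF, 0 °C; then 9, NaI (0.2 equiv), 60 °C
Reagents that add atoms: none
Why: SN2 C-alkylation of the soft phosphonoacetate enolate at the primary sulfonate; the vinyl iodide is inert and the excess of 12 suppresses dialkylation.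

Step 8
Reactants: 5 3,3-dimethylhex-5-en-1-ol; 13 2-(trimethylsilyl)ethyl (5E)-2-(diethoxyphosphoryl)-6-iodohept-5-enoate
Product: 15 2-(trimethylsilyl)ethyl (5E)-2-(diethoxyphosphoryl)-12-hydroxy-6,10,10-trimethyldodec-5-enoate, via B-alkyl-9-BBN borane 14 (not isolated)
Conditions: 5 (1.3 equiv), 9-BBN (2.2 equiv per 5), THF, 0 °C → rt; then 13, Pd(dppf)Cl2 (5 mol%), AsPh3, Cs2CO3, DMF/H2O, rt
Reagents that add atoms: none
Why: Anti-Markovnikov hydroboration followed by B-alkyl Suzuki–Miyaura coupling joins the two fragments with retention of the vinyl iodide geometry, giving the (E)-trisubstituted alkene; the borinate on oxygen hydrolyses on work-up.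

Step 9
Reactants: 15 2-(trimethylsilyl)ethyl (5E)-2-(diethoxyphosphoryl)-12-hydroxy-6,10,10-trimethyldodec-5-enoate
Product: 16 2-(trimethylsilyl)ethyl 2-(diethoxyphosphoryl)-4-[(2R,3R)-3-(6-hydroxy-4,4-dimethylhexyl)-3-methyloxiran-2-yl]butanoate
Conditions: D-fructose-derived Shi ketone (30 mol%), Oxone (KHSO5), K2CO3, Bu4NHSO4, MeCN/CH2(OMe)2, aq. Na2B4O7/Na2EDTA buffer (pH 10.5), −10 → 0 °C
Reagents that add atoms: potassium peroxymonosulfate KHSO5 (active part of Oxone), [K+].[O-]S(=O)(=O)OO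
Why: Shi asymmetric epoxidation: the chiral dioxirane delivers oxygen through a spiro transition state to the face of the (E)-trisubstituted alkene that gives the (R,R)-epoxide, as it does for trans- and trisubstituted alkenes in general.

Step 10
Reactants: 16 2-(trimethylsilyl)ethyl 2-(diethoxyphosphoryl)-4-[(2R,3R)-3-(6-hydroxy-4,4-dimethylhexyl)-3-methyloxiran-2-yl]butanoate
Product: 17 2-(trimethylsilyl)ethyl 2-(diethoxyphosphoryl)-4-[(2R,3R)-3-(4,4-dimethyl-6-oxohexyl)-3-methyloxiran-2-yl]butanoate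
Conditions: Dess–Martin periodinane, NaHCO3, CH2Cl2, 0 °C → rt
Reagents that add atoms: none
Why: Buffered Dess–Martin oxidation gives the aldehyde without acid, so the epoxide and the phosphonoacetate survive.

Step 11
Reactants: 17 2-(trimethylsilyl)ethyl 2-(diethoxyphosphoryl)-4-[(2R,3R)-3-(4,4-dimethyl-6-oxohexyl)-3-methyloxiran-2-yl]butanoate
Product: 18 2-(trimethylsilyl)ethyl 4-{(2R,3R)-3-[(5S)-5-(benzoyloxy)-4,4-dimethyl-6-oxohexyl]-3-methyloxiran-2-yl}-2-(diethoxyphosphoryl)butanoate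
Conditions: (S)-2-(triphenylmethyl)pyrrolidine (10–20 mol%), dibenzoyl peroxide (1.1 equiv), hydroquinone (10 mol%), THF, 0 °C; cold NaHCO3 wash, short silica plug, used the same day
Reagents that add atoms: dibenzoyl peroxide, O=C(OOC(=O)c1ccccc1)c1ccccc1
Why: Enamine-catalysed α-benzoyloxylation: the (E)-enamine attacks the peroxide O–O bond on the face opposite the trityl group, which sets the (S)-acyloxy aldehyde (the R centre of the target once the aldehyde carbon becomes an alkene carbon).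

Step 12
Reactants: 18 2-(trimethylsilyl)ethyl 4-{(2R,3R)-3-[(5S)-5-(benzoyloxy)-4,4-dimethyl-6-oxohexyl]-3-methyloxiran-2-yl}-2-(diethoxyphosphoryl)butanoate
Product: 19 2-(trimethylsilyl)ethyl (1R,4E,6R,11R)-6-(benzoyloxy)-7,7,11-trimethyl-12-oxabicyclo[9.1.0]dodec-4-ene-4-carboxylate
Conditions: slow addition (10 h) of 18 to LiCl (10 equiv), DBU (2 equiv), MeCN, 0 °C → rt, final 1 mM
Reagents that add atoms: none
Why: Intramolecular Horner–Wadsworth–Emmons olefination under Masamune–Roush conditions closes the eleven-membered ring; the usual preference for the ester trans to the aldehyde-derived substituent coincides with the less strained in-ring cis arrangement, and the mild base with no β-hydrogen on the aldehyde limits epimerisation of the benzoate centre.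

Step 13
Reactants: 19 2-(trimethylsilyl)ethyl (1R,4E,6R,11R)-6-(benzoyloxy)-7,7,11-trimethyl-12-oxabicyclo[9.1.0]dodec-4-ene-4-carboxylate
Product: 20 (1R,4E,6R,11R)-6-(benzoyloxy)-7,7,11-trimethyl-12-oxabicyclo[9.1.0]dodec-4-ene-4-carboxylic acid
Conditions: Bu4NF (3 equiv), THF, 0 °C → rt; then cold 0.1 M HCl to pH 4
Reagents that add atoms: none
Why: Fluoride attacks silicon and the ester fragments by β-elimination (ethene and Me3SiF), which frees the acid under conditions that leave the neopentylic benzoate, the enoate and the epoxide intact.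

## Compound list

1 | diethyl 2-(propan-2-ylidene)propanedioate | CCOC(=O)C(=C(C)C)C(=O)OCC | starting material
2 | allylmagnesium bromide | C=CC[Mg]Br | starting material
3 | diethyl 2-(2-methylpent-4-en-2-yl)propanedioate | CCOC(=O)C(C(=O)OCC)C(C)(C)CC=C | intermediate
4 | ethyl 3,3-dimethylhex-5-enoate | CCOC(=O)CC(C)(C)CC=C | intermediate
5 | 3,3-dimethylhex-5-en-1-ol | OCCC(C)(C)CC=C | intermediate
6 | pent-3-yn-1-ol | CC#CCCO | starting material
7 | pent-3-yn-1-yl 4-methylbenzenesulfonate | CC#CCCOS(=O)(=O)c1ccc(C)cc1 | intermediate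
8 | chlorobis(cyclopentadienyl)[(2E)-5-(tosyloxy)pent-2-en-2-yl]zirconium | C/C(=C\CCOS(=O)(=O)c1ccc(C)cc1)[Zr](Cl)(C1C=CC=C1)C1C=CC=C1 | intermediate
9 | (3E)-4-iodopent-3-en-1-yl 4-methylbenzenesulfonate | C/C(I)=C\CCOS(=O)(=O)c1ccc(C)cc1 | intermediate
10 | 2-(diethoxyphosphoryl)acetic acid | CCOP(=O)(CC(=O)O)OCC | starting material
11 | 2-(trimethylsilyl)ethanol | C[Si](C)(C)CCO | starting material
12 | 2-(trimethylsilyl)ethyl 2-(diethoxyphosphoryl)acetate | CCOP(=O)(CC(=O)OCC[Si](C)(C)C)OCC | intermediate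
13 | 2-(trimethylsilyl)ethyl (5E)-2-(diethoxyphosphoryl)-6-iodohept-5-enoate | CCOP(=O)(OCC)C(CC/C=C(\C)I)C(=O)OCC[Si](C)(C)C | intermediate
14 | 9-{6-[(9-borabicyclo[3.3.1]nonan-9-yl)oxy]-4,4-dimethylhexyl}-9-borabicyclo[3.3.1]nonane | CC(C)(CCCB1C2CCCC1CCC2)CCOB1C2CCCC1CCC2 | intermediate
15 | 2-(trimethylsilyl)ethyl (5E)-2-(diethoxyphosphoryl)-12-hydroxy-6,10,10-trimethyldodec-5-enoate | CCOP(=O)(OCC)C(CC/C=C(\C)CCCC(C)(C)CCO)C(=O)OCC[Si](C)(C)C | intermediate
16 | 2-(trimethylsilyl)ethyl 2-(diethoxyphosphoryl)-4-[(2R,3R)-3-(6-hydroxy-4,4-dimethylhexyl)-3-methyloxiran-2-yl]butanoate | OCCC(C)(C)CCC[C@@]1(C)O[C@@H]1CCC(P(=O)(OCC)OCC)C(=O)OCC[Si](C)(C)C | intermediate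
17 | 2-(trimethylsilyl)ethyl 2-(diethoxyphosphoryl)-4-[(2R,3R)-3-(4,4-dimethyl-6-oxohexyl)-3-methyloxiran-2-yl]butanoate | O=CCC(C)(C)CCC[C@@]1(C)O[C@@H]1CCC(P(=O)(OCC)OCC)C(=O)OCC[Si](C)(C)C | intermediate
18 | 2-(trimethylsilyl)ethyl 4-{(2R,3R)-3-[(5S)-5-(benzoyloxy)-4,4-dimethyl-6-oxohexyl]-3-methyloxiran-2-yl}-2-(diethoxyphosphoryl)butanoate | O=C[C@@H](OC(=O)c1ccccc1)C(C)(C)CCC[C@@]1(C)O[C@@H]1CCC(P(=O)(OCC)OCC)C(=O)OCC[Si](C)(C)C | intermediate
19 | 2-(trimethylsilyl)ethyl (1R,4E,6R,11R)-6-(benzoyloxy)-7,7,11-trimethyl-12-oxabicyclo[9.1.0]dodec-4-ene-4-carboxylate | CC1(C)CCC[C@@]2(C)O[C@@H]2CC/C(C(=O)OCC[Si](C)(C)C)=C\[C@H]1OC(=O)c1ccccc1 | intermediate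
20 | (1R,4E,6R,11R)-6-(benzoyloxy)-7,7,11-trimethyl-12-oxabicyclo[9.1.0]dodec-4-ene-4-carboxylic acid | CC1(C)CCC[C@@]2(C)O[C@@H]2CC/C(C(=O)O)=C\[C@H]1OC(=O)c1ccccc1 | target

## Step count and risks

Total step count: 13. Longest linear sequence: 9 steps (1, 2, 3, 8, 9, 10, 11, 12, 13; the branch 4, 5, 7, 8–13 is equally long).

**Step 11 (α-benzoyloxylation of a β-quaternary aldehyde carrying an epoxide and a phosphonate).** The fallback sets out from 17 and comes back at 19. Aldehyde 17 is α-aminoxylated with nitrosobenzene under D-proline catalysis (DMSO, 0 °C), a hydrogen-bond-directed enamine reaction with a smaller electrophile that gives the same (S) sense, to give 2-(trimethylsilyl)ethyl 4-{(2R,3R)-3-[(5S)-5-(anilinooxy)-4,4-dimethyl-6-oxohexyl]-3-methyloxiran-2-yl}-2-(diethoxyphosphoryl)butanoate F1. This is cyclised at once under the LiCl/DBU high-dilution conditions of step 12 to 2-(trimethylsilyl)ethyl (1R,4E,6R,11R)-6-(anilinooxy)-7,7,11-trimethyl-12-oxabicyclo[9.1.0]dodec-4-ene-4-carboxylate F2. Reductive N–O cleavage (Zn dust, AcOH/THF, 0 °C) gives 2-(trimethylsilyl)ethyl (1R,4E,6R,11R)-6-hydroxy-7,7,11-trimethyl-12-oxabicyclo[9.1.0]dodec-4-ene-4-carboxylate F3, and benzoylation (BzCl, pyridine, DMAP, CH2Cl2) gives 19.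

**Step 12 (closure of the eleven-membered ring; oligomerisation or epimerisation next to the aldehyde).** The fallback sets out from 5 and 13 and comes back at 19. The olefination is run between two molecules and the ring is closed at the other alkene:
- 5 is oxidised (Dess–Martin periodinane, NaHCO3) to 3,3-dimethylhex-5-enal F4.
- F4 is benzoyloxylated as in step 11 to (2S)-3,3-dimethyl-1-oxohex-5-en-2-yl benzoate F5.
- Horner–Wadsworth–Emmons reaction of F5 with 13 (LiCl, DBU, MeCN) gives 2-(trimethylsilyl)ethyl (2E,4R)-4-(benzoyloxy)-2-[(3E)-4-iodopent-3-en-1-yl]-5,5-dimethylocta-2,7-dienoate F6.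
- 9-BBN adds to the terminal alkene only, giving 2-(trimethylsilyl)ethyl (2E,4R)-4-(benzoyloxy)-8-(9-borabicyclo[3.3.1]nonan-9-yl)-2-[(3E)-4-iodopent-3-en-1-yl]-5,5-dimethyloct-2-enoate F7, which is not isolated.
- Pd(dppf)Cl2, AsPh3 and Cs2CO3 in DMF/THF/H2O at 2 mM close the ring by intramolecular B-alkyl Suzuki coupling to 2-(trimethylsilyl)ethyl (1E,3R,8E)-3-(benzoyloxy)-4,4,8-trimethylcycloundeca-1,8-diene-1-carboxylate F8.
- Shi epoxidation with the same ketone oxidises the electron-rich trisubstituted alkene and leaves the enoate alone, giving 19. The facial outcome on the ring would have to be confirmed, because ring conformation now competes with the catalyst.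

**Step 8 (palladium coupling in the presence of a free hydroxyl, an acidic phosphonoacetate C–H and a homoallylic phosphonate that could C-vinylate).** The fallback sets out from 9 and 14 (made from 5) and comes back at 15. The order of the two C–C bond formations is reversed. Borane 14 is coupled with iodo sulfonate 9 under the same catalyst to give (3E)-10-hydroxy-4,8,8-trimethyldec-3-en-1-yl 4-methylbenzenesulfonate F9. The sodium enolate of 12 (NaH, DMF, NaI, 60 °C) is then alkylated with F9 to give 15.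

## Further compounds

F1 | step 11 | 2-(trimethylsilyl)ethyl 4-{(2R,3R)-3-[(5S)-5-(anilinooxy)-4,4-dimethyl-6-oxohexyl]-3-methyloxiran-2-yl}-2-(diethoxyphosphoryl)butanoate | O=C[C@@H](ONc1ccccc1)C(C)(C)CCC[C@@]1(C)O[C@@H]1CCC(P(=O)(OCC)OCC)C(=O)OCC[Si](C)(C)C
F2 | step 11 | 2-(trimethylsilyl)ethyl (1R,4E,6R,11R)-6-(anilinooxy)-7,7,11-trimethyl-12-oxabicyclo[9.1.0]dodec-4-ene-4-carboxylate | CC1(C)CCC[C@@]2(C)O[C@@H]2CC/C(C(=O)OCC[Si](C)(C)C)=C\[C@H]1ONc1ccccc1
F3 | step 11 | 2-(trimethylsilyl)ethyl (1R,4E,6R,11R)-6-hydroxy-7,7,11-trimethyl-12-oxabicyclo[9.1.0]dodec-4-ene-4-carboxylate | CC1(C)CCC[C@@]2(C)O[C@@H]2CC/C(C(=O)OCC[Si](C)(C)C)=C\[C@H]1O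
F4 | step 12 | 3,3-dimethylhex-5-enal | O=CCC(C)(C)CC=C
F5 | step 12 | (2S)-3,3-dimethyl-1-oxohex-5-en-2-yl benzoate | O=C[C@@H](OC(=O)c1ccccc1)C(C)(C)CC=C
F6 | step 12 | 2-(trimethylsilyl)ethyl (2E,4R)-4-(benzoyloxy)-2-[(3E)-4-iodopent-3-en-1-yl]-5,5-dimethylocta-2,7-dienoate | C=CCC(C)(C)[C@H](OC(=O)c1ccccc1)/C=C(\CC/C=C(\C)I)C(=O)OCC[Si](C)(C)C
F7 | step 12 | 2-(trimethylsilyl)ethyl (2E,4R)-4-(benzoyloxy)-8-(9-borabicyclo[3.3.1]nonan-9-yl)-2-[(3E)-4-iodopent-3-en-1-yl]-5,5-dimethyloct-2-enoate | CC(C)(CCCB1C2CCCC1CCC2)[C@H](OC(=O)c1ccccc1)/C=C(\CC/C=C(\C)I)C(=O)OCC[Si](C)(C)C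
F8 | step 12 | 2-(trimethylsilyl)ethyl (1E,3R,8E)-3-(benzoyloxy)-4,4,8-trimethylcycloundeca-1,8-diene-1-carboxylate | CC1(C)CCC/C(C)=C/CC/C(C(=O)OCC[Si](C)(C)C)=C\[C@H]1OC(=O)c1ccccc1
F9 | step 8 | (3E)-10-hydroxy-4,8,8-trimethyldec-3-en-1-yl 4-methylbenzenesulfonate | OCCC(C)(C)CCC/C(C)=C/CCOS(=O)(=O)c1ccc(C)cc1
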